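**Plan**
Retrosynthesis: the imide C–N bond and C12–C13 are cut first (Evans aldol of a C12 aldehyde); then C8–C9 and C5–C10 together (intramolecular Diels–Alder); then C6–C7 (Negishi coupling), C9–C11 with C10–CH3 (carboalumination), C5–C6 (Takai) and C3–C4 with C1–C10 (two openings of epichlorohydrin).
Forward: a linear C1–C11 chain is built from (S)-epichlorohydrin; rings A and B arise together in the cycloaddition; C12 is added, ring B is adjusted (ketone, 7β-alcohol, acetate) and the succinimide is closed last.
Enabling feature: ring B carries its C7 oxygen next to the C8 exocyclic methylene, the footprint of a 2-alkoxy vinylallene C5=C6–C7(OMe)=C8=CH2 adding to the C9=C10 alkene; C1–C4 of ring A serve as the tether.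
Stereochemistry: C2 from (S)-epichlorohydrin with one SN2 inversion; C5, C9 and C10 from the cycloaddition (E-alkene, endo mode, equatorial chlorine); C7 by axial hydride delivery; C12 and C13 from the (R)-benzyl oxazolidinone.
Numbering: terpenoid numbering and α/β descriptors are used for the bicyclic compounds (all 5α-H, 10β-CH3); the exocyclic methylene carbon is C12 in drimane names and C17 in labdane names.

Key step: step 8

Step 1
Reactants: 1 (S)-epichlorohydrin; 2 (trimethylsilyl)acetylene
Product: 4 (2S)-1-chloro-5-(trimethylsilyl)pent-4-yn-2-ol, via lithium (trimethylsilyl)acetylide 3 (not isolated)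
Conditions: 2, n-BuLi, THF, −78 °C; BF3·OEt2; then 1, −78 °C; aq. NH4Cl
Reagents that add atoms: none
Why: The BF3-activated epoxide is opened by the lithium acetylide at its unsubstituted carbon (Yamaguchi-type alkynylation), so the stereocentre and the C–Cl bond are untouched.

Step 2
Reactants: 4 (2S)-1-chloro-5-(trimethylsilyl)pent-4-yn-2-ol; 5 isobutyronitrile
Product: 9 (4S)-4-hydroxy-2,2-dimethylhept-6-ynenitrile, via lithiated isobutyronitrile 6 (not isolated), via silylalkynyl epoxide 7 (not isolated), via C-silyl hydroxy nitrile 8 (not isolated)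
Conditions: 5, LiN(iPr)2 (2.2 equiv each), THF, −78 → 23 °C; then MeOH, K2CO3, 23 °C
Reagents that add atoms: none
Why: The alkoxide closes to the terminal epoxide, which the nitrile-stabilised carbanion opens at CH2 (SN2 alkylation of a metallated nitrile, stereocentre not involved), and methanolysis then removes the alkynyl silyl group.

Step 3
Reactants: 9 (4S)-4-hydroxy-2,2-dimethylhept-6-ynenitrile
Product: 10 (4R)-4-chloro-2,2-dimethylhept-6-ynenitrile
Conditions: PPh3, N-chlorosuccinimide, THF, 0 → 23 °C
Reagents that add atoms: N-chlorosuccinimide, ClN1C(=O)CCC1=O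
Why: Appel-type chlorination, in which chloride displaces the alkoxyphosphonium group by SN2 with inversion and so sets the chloride stereocentre (the future C2).

Step 4
Reactants: 10 (4R)-4-chloro-2,2-dimethylhept-6-ynenitrile
Product: 12 (4R)-4-chloro-2,2-dimethylhept-6-ynal, via N-aluminio aldimine 11 (not isolated)
Conditions: iBu2AlH, toluene, −78 → 0 °C; then 1 M HCl (aq), 0 °C
Reagents that add atoms: water, O
Why: One hydride adds to the hindered nitrile and the aluminium aldimine resists further reduction until it is hydrolysed (partial nitrile reduction); the secondary chloride and the alkyne are inert at low temperature.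

Step 5
Reactants: 12 (4R)-4-chloro-2,2-dimethylhept-6-ynal
Product: 13 (1E,5R)-5-chloro-1-iodo-3,3-dimethyloct-1-en-7-yne
Conditions: CrCl2, CHI3, THF/dioxane, 0 → 23 °C
Reagents that add atoms: iodoform, IC(I)I
Why: Takai olefination through a geminal dichromium species should give the E-alkenyl iodide, strongly favoured for an α-quaternary aldehyde, under non-basic conditions that spare the chloride and the alkyne.

Step 6
Reactants: 13 (1E,5R)-5-chloro-1-iodo-3,3-dimethyloct-1-en-7-yne
Product: 15 methyl (2E,5R,8E)-5-chloro-9-iodo-3,7,7-trimethylnona-2,8-dienoate, via alkenyl(dimethyl)alane 14 (not isolated)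
Conditions: AlMe3, Cp2ZrCl2 (0.25 equiv), CH2Cl2, 0 → 23 °C; then ClCO2Me, 0 °C
Reagents that add atoms: trimethylaluminium, C[Al](C)C; methyl chloroformate, COC(Cl)=O
Why: Negishi zirconium-catalysed carboalumination adds methyl and aluminium syn across the terminal alkyne with methyl at the internal carbon, and acylation of the alkenylalane with retention fixes the E-enoate (ester cis to the methyl group).

Step 7
Reactants: 15 methyl (2E,5R,8E)-5-chloro-9-iodo-3,7,7-trimethylnona-2,8-dienoate; 16 methoxyallene
Product: 19 methyl (2E,5R,8E)-5-chloro-10-methoxy-3,7,7-trimethyldodeca-2,8,10,11-tetraenoate, via 1-lithio-1-methoxyallene 17 (not isolated), via (1-methoxyallenyl)zinc chloride 18 (not isolated)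
Conditions: 16, n-BuLi, THF, −40 °C; ZnCl2; then 15, Pd(PPh3)4 (5 mol %), THF, 23 °C; filtration through basic alumina
Reagents that add atoms: none
Why: Negishi coupling of the α-alkoxyallenylzinc halide with the alkenyl iodide under zerovalent palladium catalysis should proceed with retention of the E-geometry and bonding at the oxygen-bearing allenyl carbon; the enoate and the alkyl chloride tolerate the organozinc.

Step 8
Reactants: 19 methyl (2E,5R,8E)-5-chloro-10-methoxy-3,7,7-trimethyldodeca-2,8,10,11-tetraenoate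
Product: 20 methyl 2α-chloro-7-methoxydrima-6,8(12)-dien-11-oate
Conditions: toluene (0.01 M), BHT, Et3N (cat.), 120 °C, sealed tube
Reagents that add atoms: none
Why: On heating, the s-cis diene C5=C6–C7(OMe)=C8 of the alkoxy vinylallene and the E-enoate C9=C10 should undergo a concerted suprafacial [4+2] cycloaddition that forms C5–C10 and C8–C9, leaves the distal allene bond as the C8 exocyclic methylene and places the enol ether at C6=C7. The closest known reaction types are the intramolecular Diels–Alder reactions of vinylallenes and of 2-oxygenated 1,3,9-decatrienes with a terminal ester on the dienophile. Ring B is closed by the cycloaddition itself and ring A by the four-carbon tether C1–C4 as a chair-like six-membered ring (type 1 closure), helped by the gem-dimethyl group at C4 and by the sterically small sp-hybridised terminus C8. The cis relation of the C9 ester and the C10 methyl follows from the E-alkene geometry, the trans ring fusion (5α-H against 10β-CH3) from the endo orientation of the ester with the tether anti, and the absolute sense from C2, because the chlorine stays equatorial in the chair-like tether and would meet both axial methyl groups on C4 and C10 if the other diene face reacted. The step needs endo over exo selectivity and one diene face; secondary orbital overlap of the ester with the electron-rich diene and the equatorial chlorine should secure these, and the tether enforces the regiochemistry. Dilution, a radical inhibitor and a trace of amine base suppress oligomerisation and hydrolysis of the enol ether.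

Step 9
Reactants: 20 methyl 2α-chloro-7-methoxydrima-6,8(12)-dien-11-oate
Product: 21 2α-chloro-7-methoxydrima-6,8(12)-dien-11-ol
Conditions: iBu2AlH, CH2Cl2, −78 → −20 °C; aq. KNaC4H4O6
Reagents that add atoms: none
Why: Hydride reduction of the hindered ester to the primary alcohol; the dienol ether, the exocyclic alkene and the secondary chloride are inert to the aluminium hydride at low temperature.

Step 10
Reactants: 21 2α-chloro-7-methoxydrima-6,8(12)-dien-11-ol
Product: 22 2α-chloro-7-methoxydrima-6,8(12)-dien-11-al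
Conditions: SO3·pyridine, DMSO, iPr2NEt, CH2Cl2, 0 °C
Reagents that add atoms: none
Why: Parikh–Doering oxidation is non-acidic and only weakly basic, so the dienol ether survives and the equatorial (thermodynamically preferred) formyl group at C9 is kept; the aldehyde is used at once.

Step 11
Reactants: 22 2α-chloro-7-methoxydrima-6,8(12)-dien-11-al
Product: 23 pinacol (11E)-2α-chloro-7-methoxy-13,14,15,16-tetranorlabda-6,8(17),11-trien-12-ylboronate
Conditions: Cl2CHBpin, CrCl2, LiI, THF, 23 °C
Reagents that add atoms: 2-(dichloromethyl)-4,4,5,5-tetramethyl-1,3,2-dioxaborolane, ClC(Cl)B1OC(C)(C)C(C)(C)O1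
Why: Takai-type boron olefination adds C12 under non-basic conditions, so the deconjugated, epimerisable C9 aldehyde neither epimerises nor moves its alkene into conjugation; the alkenyl boronate is a latent aldehyde that is stable to acid, hydride and acylation.

Step 12
Reactants: 23 pinacol (11E)-2α-chloro-7-methoxy-13,14,15,16-tetranorlabda-6,8(17),11-trien-12-ylboronate
Product: 24 pinacol (11E)-2α-chloro-7-oxo-13,14,15,16-tetranorlabda-8(17),11-dien-12-ylboronate
Conditions: 0.5 M HCl (aq), THF, 0 °C
Reagents that add atoms: water, O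
Why: Enol ether hydrolysis: C-protonation at C6 of the electron-rich 2-methoxydiene and loss of methanol unveil the C7 ketone conjugated with the exocyclic methylene; the alkenyl boronate and the chloride are stable to dilute acid.

Step 13
Reactants: 24 pinacol (11E)-2α-chloro-7-oxo-13,14,15,16-tetranorlabda-8(17),11-dien-12-ylboronate
Product: 25 pinacol (11E)-2α-chloro-7β-hydroxy-13,14,15,16-tetranorlabda-8(17),11-dien-12-ylboronate
Conditions: NaBH4, CeCl3·7H2O, MeOH, −78 °C
Reagents that add atoms: none
Why: Luche 1,2-reduction of the enone; the small hydride should attack C7 along the axial α trajectory of the ring B chair, past only the axial hydrogens at C5 and C9, to give the equatorial 7β-alcohol.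

Step 14
Reactants: 25 pinacol (11E)-2α-chloro-7β-hydroxy-13,14,15,16-tetranorlabda-8(17),11-dien-12-ylboronate
Product: 26 pinacol (11E)-7β-acetoxy-2α-chloro-13,14,15,16-tetranorlabda-8(17),11-dien-12-ylboronate
Conditions: Ac2O, DMAP (cat.), pyridine, CH2Cl2, 23 °C
Reagents that add atoms: acetic anhydride, CC(=O)OC(C)=O
Why: DMAP-catalysed acylation of the equatorial allylic alcohol with retention at C7; it is done before the second hydroxyl (C12) exists, so no differentiation is needed.

Step 15
Reactants: 26 pinacol (11E)-7β-acetoxy-2α-chloro-13,14,15,16-tetranorlabda-8(17),11-dien-12-ylboronate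
Product: 27 7β-acetoxy-2α-chloro-13,14,15,16-tetranorlabd-8(17)-en-12-al
Conditions: NaBO3·4H2O, THF/H2O (1:1), 23 °C
Reagents that add atoms: sodium perborate, B(=O)O[O-].[Na+]
Why: Oxidation of the alkenyl C–B bond (1,2-shift of carbon from boron to the peroxide oxygen) gives the enol and hence the C12 aldehyde with C11 as CH2; perborate is mild enough to spare the acetate and the exocyclic alkene.

Step 16
Reactants: 28 (R)-4-benzyl-2-oxazolidinone; 29 3-cyanopropanoic acid
Product: 31 (4R)-4-benzyl-3-(3-cyanopropanoyl)-1,3-oxazolidin-2-one, via pivalic mixed anhydride 30 (not isolated)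
Conditions: 29, tBuCOCl, Et3N, THF, −20 °C; then 28, LiCl, 23 °C
Reagents that add atoms: none
Why: Standard auxiliary loading: the mixed pivalic anhydride acylates the oxazolidinone nitrogen at the less hindered carbonyl, assisted by LiCl.

Step 17
Reactants: 27 7β-acetoxy-2α-chloro-13,14,15,16-tetranorlabd-8(17)-en-12-al; 31 (4R)-4-benzyl-3-(3-cyanopropanoyl)-1,3-oxazolidin-2-one
Product: 33 N-[(12S,13R)-7β-acetoxy-2α-chloro-12-hydroxy-15-nitrilolabd-8(17)-en-16-oyl]-(4R)-4-benzyl-1,3-oxazolidin-2-one, via dibutylboron Z-enolate 32 (not isolated)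
Conditions: 31, Bu2BOTf, iPr2NEt, CH2Cl2, −78 → 0 °C; then 27, −78 → 0 °C; pH 7 buffer, MeOH, H2O2, 0 °C
Reagents that add atoms: none
Why: Evans syn aldol: the Z-boron enolate reacts through a Zimmerman–Traxler chair on the enolate face away from the benzyl group, which should set 12S and 13R (syn); the nitrile does not interfere with soft enolisation, and reagent control overrides the remote stereocentres of the aldehyde.

Step 18
Reactants: 33 N-[(12S,13R)-7β-acetoxy-2α-chloro-12-hydroxy-15-nitrilolabd-8(17)-en-16-oyl]-(4R)-4-benzyl-1,3-oxazolidin-2-one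
Product: 35 haterumaimide N, via primary amide 34 (not isolated)
Conditions: [PtH(PMe2OH)(PMe2O)2H] (5 mol %), EtOH/H2O (4:1), 70 °C; then Et3N (cat.), 23 °C
Reagents that add atoms: water, O
Why: The neutral platinum hydride catalyst hydrates the nitrile to the primary amide, whose nitrogen then attacks the activated N-acyl oxazolidinone carbonyl (5-exo-trig N-acylation) to close the succinimide and expel the auxiliary; neutral to weakly basic conditions should spare the allylic acetate, the chloride and the β-hydroxy imide stereocentres.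

**Compound list**
1 | (S)-epichlorohydrin [(2S)-2-(chloromethyl)oxirane] | ClC[C@@H]1CO1 | starting material
2 | (trimethylsilyl)acetylene | C#C[Si](C)(C)C | starting material
3 | lithium (trimethylsilyl)acetylide | [Li]C#C[Si](C)(C)C | intermediate
4 | (2S)-1-chloro-5-(trimethylsilyl)pent-4-yn-2-ol | ClC[C@@H](O)CC#C[Si](C)(C)C | intermediate
5 | isobutyronitrile (2-methylpropanenitrile) | CC(C)C#N | starting material
6 | 2-lithio-2-methylpropanenitrile | [Li]C(C)(C)C#N | intermediate
7 | (2S)-2-[3-(trimethylsilyl)prop-2-yn-1-yl]oxirane | C[Si](C)(C)C#CC[C@H]1CO1 | intermediate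
8 | (4R)-4-hydroxy-2,2-dimethyl-7-(trimethylsilyl)hept-6-ynenitrile | N#CC(C)(C)C[C@@H](O)CC#C[Si](C)(C)C | intermediate
9 | (4S)-4-hydroxy-2,2-dimethylhept-6-ynenitrile | N#CC(C)(C)C[C@@H](O)CC#C | intermediate
10 | (4R)-4-chloro-2,2-dimethylhept-6-ynenitrile | N#CC(C)(C)C[C@H](Cl)CC#C | intermediate
11 | N-(diisobutylaluminio)imine of (4R)-4-chloro-2,2-dimethylhept-6-ynal | CC(C)C[Al](CC(C)C)N=CC(C)(C)C[C@H](Cl)CC#C | intermediate
12 | (4R)-4-chloro-2,2-dimethylhept-6-ynal | O=CC(C)(C)C[C@H](Cl)CC#C | intermediate
13 | (1E,5R)-5-chloro-1-iodo-3,3-dimethyloct-1-en-7-yne | I/C=C/C(C)(C)C[C@H](Cl)CC#C | intermediate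
14 | dimethyl[(1E,7E)-4-chloro-8-iodo-2,6,6-trimethylocta-1,7-dien-1-yl]alane (C–Cl configuration as in 13; Al cis to the new methyl) | C[Al](C)/C=C(\C)C[C@@H](Cl)CC(C)(C)/C=C/I | intermediate
15 | methyl (2E,5R,8E)-5-chloro-9-iodo-3,7,7-trimethylnona-2,8-dienoate | COC(=O)/C=C(\C)C[C@@H](Cl)CC(C)(C)/C=C/I | intermediate
16 | methoxyallene (1-methoxypropa-1,2-diene) | COC=C=C | starting material
17 | 1-lithio-1-methoxyallene | [Li]C(OC)=C=C | intermediate
18 | (1-methoxyallenyl)zinc chloride | COC(=C=C)[Zn]Cl | intermediate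
19 | methyl (2E,5R,8E)-5-chloro-10-methoxy-3,7,7-trimethyldodeca-2,8,10,11-tetraenoate | COC(=O)/C=C(\C)C[C@@H](Cl)CC(C)(C)/C=C/C(OC)=C=C | intermediate
20 | methyl 2α-chloro-7-methoxydrima-6,8(12)-dien-11-oate (trans-decalin; 9β-CO2CH3) | C=C1C(OC)=C[C@H]2C(C)(C)C[C@H](Cl)C[C@]2(C)[C@H]1C(=O)OC | intermediate
21 | 2α-chloro-7-methoxydrima-6,8(12)-dien-11-ol | C=C1C(OC)=C[C@H]2C(C)(C)C[C@H](Cl)C[C@]2(C)[C@H]1CO | intermediate
22 | 2α-chloro-7-methoxydrima-6,8(12)-dien-11-al | C=C1C(OC)=C[C@H]2C(C)(C)C[C@H](Cl)C[C@]2(C)[C@H]1C=O | intermediate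
23 | pinacol (11E)-2α-chloro-7-methoxy-13,14,15,16-tetranorlabda-6,8(17),11-trien-12-ylboronate | C=C1C(OC)=C[C@H]2C(C)(C)C[C@H](Cl)C[C@]2(C)[C@H]1/C=C/B3OC(C)(C)C(C)(C)O3 | intermediate
24 | pinacol (11E)-2α-chloro-7-oxo-13,14,15,16-tetranorlabda-8(17),11-dien-12-ylboronate | C=C1C(=O)C[C@H]2C(C)(C)C[C@H](Cl)C[C@]2(C)[C@H]1/C=C/B3OC(C)(C)C(C)(C)O3 | intermediate
25 | pinacol (11E)-2α-chloro-7β-hydroxy-13,14,15,16-tetranorlabda-8(17),11-dien-12-ylboronate | C=C1[C@@H](O)C[C@H]2C(C)(C)C[C@H](Cl)C[C@]2(C)[C@H]1/C=C/B3OC(C)(C)C(C)(C)O3 | intermediate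
26 | pinacol (11E)-7β-acetoxy-2α-chloro-13,14,15,16-tetranorlabda-8(17),11-dien-12-ylboronate | C=C1[C@@H](OC(C)=O)C[C@H]2C(C)(C)C[C@H](Cl)C[C@]2(C)[C@H]1/C=C/B3OC(C)(C)C(C)(C)O3 | intermediate
27 | 7β-acetoxy-2α-chloro-13,14,15,16-tetranorlabd-8(17)-en-12-al | C=C1[C@@H](OC(C)=O)C[C@H]2C(C)(C)C[C@H](Cl)C[C@]2(C)[C@H]1CC=O | intermediate
28 | (R)-4-benzyl-2-oxazolidinone | O=C1N[C@H](Cc2ccccc2)CO1 | starting material
29 | 3-cyanopropanoic acid | N#CCCC(=O)O | starting material
30 | 3-cyanopropanoic pivalic anhydride | N#CCCC(=O)OC(=O)C(C)(C)C | intermediate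
31 | (4R)-4-benzyl-3-(3-cyanopropanoyl)-1,3-oxazolidin-2-one | N#CCCC(=O)N1[C@H](Cc2ccccc2)COC1=O | intermediate
32 | dibutylboron (Z)-enolate of 31 | CCCCB(CCCC)O/C(=C\CC#N)N1[C@H](Cc2ccccc2)COC1=O | intermediate
33 | N-[(12S,13R)-7β-acetoxy-2α-chloro-12-hydroxy-15-nitrilolabd-8(17)-en-16-oyl]-(4R)-4-benzyl-1,3-oxazolidin-2-one (C13 carries CH2CN; syn aldol adduct) | C=C1[C@@H](OC(C)=O)C[C@H]2C(C)(C)C[C@H](Cl)C[C@]2(C)[C@H]1C[C@H](O)[C@@H](CC#N)C(=O)N1[C@H](Cc2ccccc2)COC1=O | intermediate
34 | N-[(12S,13R)-7β-acetoxy-15-amino-2α-chloro-12-hydroxy-15-oxolabd-8(17)-en-16-oyl]-(4R)-4-benzyl-1,3-oxazolidin-2-one | C=C1[C@@H](OC(C)=O)C[C@H]2C(C)(C)C[C@H](Cl)C[C@]2(C)[C@H]1C[C@H](O)[C@@H](CC(N)=O)C(=O)N1[C@H](Cc2ccccc2)COC1=O | intermediate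
35 | haterumaimide N | C=C1[C@@H](OC(C)=O)C[C@H]2C(C)(C)C[C@H](Cl)C[C@]2(C)[C@H]1C[C@H](O)[C@H]1CC(=O)NC1=O | target

**Step count**
Total steps: 18. Longest linear sequence: 17 (steps 1–15, 17 and 18; step 16 prepares the aldol partner).

**Steps most likely to fail**

Step 8. Oligomerisation or hydrolysis of the allenyl enol ether may outpace a slow cycloaddition, because the tether pairs the nucleophilic diene terminus C8 with the α-carbon of the enoate. Endo/exo discrimination may also be incomplete, giving cis-fused material. Fallback: the dienophile is raised to the aldehyde oxidation level before the cycloaddition. Setting out from 15, iBu2AlH (CH2Cl2, −78 °C) gives (2E,5R,8E)-5-chloro-9-iodo-3,7,7-trimethylnona-2,8-dien-1-ol F1. Negishi coupling of its zinc alkoxide with an excess of 18 (Pd(PPh3)4, THF) gives (2E,5R,8E)-5-chloro-10-methoxy-3,7,7-trimethyldodeca-2,8,10,11-tetraen-1-ol F2. MnO2 (CH2Cl2, 23 °C) gives (2E,5R,8E)-5-chloro-10-methoxy-3,7,7-trimethyldodeca-2,8,10,11-tetraenal F3. This enal is a stronger and more endo-selective dienophile and should cyclise at 60–80 °C directly to aldehyde 22, where the route is rejoined before step 11; steps 9 and 10 are then not needed.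

Step 7. The allenylzinc may couple through its γ-carbon to give the propargylic ynol ether isomer, or the acid-labile 2-alkoxy vinylallene may be protonated during isolation. Fallback: the heteroatom-bearing allene is made by an SN2′ borylation instead of an allenyl metal coupling. From 15, Sonogashira coupling (Pd(PPh3)2Cl2, CuI, Et3N, THF) with methyl prop-2-yn-1-yl carbonate gives methyl (2E,5R,8E)-5-chloro-12-[(methoxycarbonyl)oxy]-3,7,7-trimethyldodeca-2,8-dien-10-ynoate F4. Copper-catalysed γ-selective borylation (B2pin2, CuCl, NaOtBu, Xantphos, THF) gives methyl (2E,5R,8E)-5-chloro-3,7,7-trimethyl-10-(4,4,5,5-tetramethyl-1,3,2-dioxaborolan-2-yl)dodeca-2,8,10,11-tetraenoate F5. Heating in toluene should give, by the same intramolecular Diels–Alder reaction, methyl 2α-chloro-7-(4,4,5,5-tetramethyl-1,3,2-dioxaborolan-2-yl)drima-6,8(12)-dien-11-oate F6. Chan–Lam-type etherification (Cu(OAc)2, Et3N, MeOH, air) converts the C7–B bond into the methyl enol ether and comes back at 20.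

Step 18. Hydration of the nitrile may stall next to the chelating β-hydroxy imide, and prolonged heating in aqueous ethanol may bring retro-aldol cleavage, epimerisation at C13 or loss of the allylic acetate. Fallback: the nitrogen is carried through the aldol reaction as the amide. Imide 31 is hydrated first with the same platinum catalyst to 4-[(4R)-4-benzyl-2-oxo-1,3-oxazolidin-3-yl]-4-oxobutanamide F7, which has no sensitive group. The boron aldol reaction of 27 with F7 (Bu2BOTf in excess so that the amide is O-borylated, iPr2NEt, CH2Cl2) should give hydroxy amide 34 directly, and Et3N at 23 °C closes the imide to 35. The fallback sets out from 27 and 31 and comes back at 34.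

**Further compounds**
F1 | step 8 | (2E,5R,8E)-5-chloro-9-iodo-3,7,7-trimethylnona-2,8-dien-1-ol | OC/C=C(\C)C[C@@H](Cl)CC(C)(C)/C=C/I
F2 | step 8 | (2E,5R,8E)-5-chloro-10-methoxy-3,7,7-trimethyldodeca-2,8,10,11-tetraen-1-ol | OC/C=C(\C)C[C@@H](Cl)CC(C)(C)/C=C/C(OC)=C=C
F3 | step 8 | (2E,5R,8E)-5-chloro-10-methoxy-3,7,7-trimethyldodeca-2,8,10,11-tetraenal | O=C/C=C(\C)C[C@@H](Cl)CC(C)(C)/C=C/C(OC)=C=C
F4 | step 7 | methyl (2E,5R,8E)-5-chloro-12-[(methoxycarbonyl)oxy]-3,7,7-trimethyldodeca-2,8-dien-10-ynoate | COC(=O)/C=C(\C)C[C@@H](Cl)CC(C)(C)/C=C/C#CCOC(=O)OC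
F5 | step 7 | methyl (2E,5R,8E)-5-chloro-3,7,7-trimethyl-10-(4,4,5,5-tetramethyl-1,3,2-dioxaborolan-2-yl)dodeca-2,8,10,11-tetraenoate | COC(=O)/C=C(\C)C[C@@H](Cl)CC(C)(C)/C=C/C(B1OC(C)(C)C(C)(C)O1)=C=C
F6 | step 7 | methyl 2α-chloro-7-(4,4,5,5-tetramethyl-1,3,2-dioxaborolan-2-yl)drima-6,8(12)-dien-11-oate | C=C1C(B3OC(C)(C)C(C)(C)O3)=C[C@H]2C(C)(C)C[C@H](Cl)C[C@]2(C)[C@H]1C(=O)OC
F7 | step 18 | 4-[(4R)-4-benzyl-2-oxo-1,3-oxazolidin-3-yl]-4-oxobutanamide | NC(=O)CCC(=O)N1[C@H](Cc2ccccc2)COC1=O
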